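**Retrosynthetic overview**

1. Feature: in the flavone half, ring A is fused to the pyranone so that C4a (bearing the C4 carbonyl) lies next to C5–O and C8a (bearing O1) lies next to C8–H. An acyl carbon and an oxygen on adjacent ring carbons, with an alkoxy group flanking the acyl carbon, is the pattern left when a carboxylic acid inserts into a 3-alkoxybenzyne.
2. Flavanone half, last bonds: global hydrogenolysis; C4–C4a by Friedel–Crafts acylation onto the mirror-symmetric tetraoxygenated ring; O1–C2 by Mitsunobu inversion of an (R)-β-hydroxy ester, which sets (2S).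
3. Flavone half, key disconnection: C4–C4a, O1–C8a and O1–C2 of the pyranone, back to 3,5-bis(benzyloxy)benzyne (from its 2-silylaryl triflate) and an arylpropiolic acid that already carries the protected ring A of the flavanone through the C6–O–C4' diaryl ether.
4. The propiolic acid comes from SNAr of 2,6-bis(benzyloxy)-4-(methoxymethoxy)phenol on 4-fluorobenzaldehyde, then Corey–Fuchs homologation and carboxylation; this phenol and the aryne precursor both derive from 3,5-bis(benzyloxy)phenol.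
5. Ring order: flavone pyranone first (step 10), flavanone pyranone second (step 18), so the base-sensitive stereocentre never sees fluoride at high temperature.

Key step: step 10

Assumption: 3,5-bis(benzyloxy)phenol (phloroglucinol dibenzyl ether) is taken as purchasable; the 4'-oxygen of the flavanone is carried as a benzyl carbonate rather than a benzyl ether, so that the C2–O bond is never a para-alkoxybenzyl ether during the Mitsunobu and Friedel–Crafts steps.

**Aryne precursor**

Step 1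
Reactants: 1 3,5-bis(benzyloxy)phenol
Product: 2 3,5-bis(benzyloxy)phenyl N-isopropylcarbamate
Conditions: i-PrNCO, Et3N (cat.), CH2Cl2, rt
Reagents that add atoms: isopropyl isocyanate, CC(C)N=C=O
Why: Base-catalysed carbamoylation of the phenol with the isocyanate installs an N-monoalkyl carbamate that directs ortho-metalation and can later be removed under mild base.

Step 2
Reactants: 2 3,5-bis(benzyloxy)phenyl N-isopropylcarbamate
Product: 6 3,5-bis(benzyloxy)-2-(trimethylsilyl)phenyl N-isopropylcarbamate, via N-silyl carbamate 3 (not isolated), via ortho-lithiated N-silyl carbamate 4 (not isolated), via N-silyl C-silyl carbamate 5 (not isolated)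
Conditions: TBSOTf, TMEDA, Et2O, 0 °C to rt; n-BuLi, TMEDA, −78 °C; Me3SiCl, −78 °C to rt; aq. NaHSO4
Reagents that add atoms: chlorotrimethylsilane, C[Si](C)(C)Cl
Why: After in situ N-silylation masks the N–H, carbamate-directed ortho-lithiation (Snieckus directed ortho-metalation) should occur at the ring carbon flanked by the carbamate and a benzyloxy group, both of which bind lithium, and the aryllithium is silylated at −78 °C before benzylic deprotonation can compete.

Step 3
Reactants: 6 3,5-bis(benzyloxy)-2-(trimethylsilyl)phenyl N-isopropylcarbamate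
Product: 8 3,5-bis(benzyloxy)-2-(trimethylsilyl)phenyl trifluoromethanesulfonate, via silylphenol 7 (not isolated)
Conditions: DBU, Et2NH, MeCN, 40 °C; then PhNTf2, rt
Reagents that add atoms: N-phenylbis(trifluoromethanesulfonimide), O=S(=O)(N(c1ccccc1)S(=O)(=O)C(F)(F)F)C(F)(F)F
Why: E1cB fragmentation of the N–H carbamate releases the phenoxide and isopropyl isocyanate (trapped by Et2NH as a urea), and O-triflation with PhNTf2 completes the standard carbamate route to ortho-silylaryl triflates.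

**Propiolic acid**

Step 4
Reactants: 1 3,5-bis(benzyloxy)phenol
Product: 10 2,6-bis(benzyloxy)-4-hydroxybenzaldehyde, via aryl iminium chloride 9 (not isolated)
Conditions: POCl3, DMF, MeCN, 0 °C to rt; then H2O, 50 °C
Reagents that add atoms: N,N-dimethylformamide, CN(C)C=O
Why: Vilsmeier–Haack formylation of the 3,5-dialkoxyphenol is expected to occur mainly para to the free hydroxyl, as it does for the dimethyl ether analogue, and the minor ortho-formyl isomer is removed by chromatography.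

Step 5
Reactants: 10 2,6-bis(benzyloxy)-4-hydroxybenzaldehyde
Product: 11 2,6-bis(benzyloxy)-4-(methoxymethoxy)benzaldehyde
Conditions: MOMCl, i-Pr2NEt, CH2Cl2, 0 °C to rt
Reagents that add atoms: chloromethyl methyl ether, COCCl
Why: O-alkylation of the acidic para-formyl phenol gives a methoxymethyl acetal that withstands base, organolithium and fluoride at high temperature and is orthogonal to the benzyl ethers.

Step 6
Reactants: 11 2,6-bis(benzyloxy)-4-(methoxymethoxy)benzaldehyde
Product: 13 2,6-bis(benzyloxy)-4-(methoxymethoxy)phenol, via aryl formate 12 (not isolated)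
Conditions: mCPBA, NaHCO3, CH2Cl2, 0 °C to rt; then K2CO3 (cat.), MeOH, rt
Reagents that add atoms: 3-chloroperoxybenzoic acid, O=C(OO)c1cccc(Cl)c1
Why: Baeyer–Villiger (Dakin-type) oxidation of the 2,4,6-trioxygenated benzaldehyde should proceed by migration of the very electron-rich aryl group, and mild methanolysis of the formate frees the phenol without touching the acetal.

Step 7
Reactants: 13 2,6-bis(benzyloxy)-4-(methoxymethoxy)phenol; 14 4-fluorobenzaldehyde
Product: 15 4-[2,6-bis(benzyloxy)-4-(methoxymethoxy)phenoxy]benzaldehyde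
Conditions: K2CO3, DMF, 110 °C, N2
Reagents that add atoms: none
Why: Nucleophilic aromatic substitution (SNAr) of the formyl-activated fluoride by the electron-rich phenoxide, a reaction type that tolerates 2,6-dialkoxy substitution on the phenol, forms the diaryl ether.

Step 8
Reactants: 15 4-[2,6-bis(benzyloxy)-4-(methoxymethoxy)phenoxy]benzaldehyde
Product: 16 1,3-bis(benzyloxy)-2-[4-(2,2-dibromoethenyl)phenoxy]-5-(methoxymethoxy)benzene
Conditions: CBr4, PPh3, Et3N, CH2Cl2, 0 °C
Reagents that add atoms: carbon tetrabromide, BrC(Br)(Br)Br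
Why: Corey–Fuchs (Ramirez) dibromo-olefination of the aromatic aldehyde with the ylide from CBr4 and PPh3, with Et3N buffering the acid that could cleave the acetal.

Step 9
Reactants: 16 1,3-bis(benzyloxy)-2-[4-(2,2-dibromoethenyl)phenoxy]-5-(methoxymethoxy)benzene
Product: 18 3-{4-[2,6-bis(benzyloxy)-4-(methoxymethoxy)phenoxy]phenyl}prop-2-ynoic acid, via lithium acetylide 17 (not isolated)
Conditions: n-BuLi (2.2 equiv), THF, −78 °C; CO2, −78 °C to rt; cold 1 M HCl
Reagents that add atoms: carbon dioxide, O=C=O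
Why: In the second stage of the Corey–Fuchs sequence, bromine–lithium exchange and Fritsch–Buttenberg–Wiechell rearrangement give the lithium acetylide, which is carboxylated by CO2 to the arylpropiolic acid.

**Key step and phenol release**

Step 10
Reactants: 18 3-{4-[2,6-bis(benzyloxy)-4-(methoxymethoxy)phenoxy]phenyl}prop-2-ynoic acid; 8 3,5-bis(benzyloxy)-2-(trimethylsilyl)phenyl trifluoromethanesulfonate
Product: 21 5,7-bis(benzyloxy)-2-{4-[2,6-bis(benzyloxy)-4-(methoxymethoxy)phenoxy]phenyl}-4H-chromen-4-one, via 3,5-bis(benzyloxy)benzyne 19 (not isolated), via ortho-hydroxyaryl ynone 20 (not isolated)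
Conditions: CsF (4 equiv), 8 (1.5 equiv), THF, 125 °C, sealed tube
Reagents that add atoms: none
Why: Fluoride desilylates 8 and loss of triflate gives aryne 19; the caesium carboxylate of 18 adds through oxygen to the aryne carbon remote from the adjacent benzyloxy group, and the aryl anion formed next to that benzyloxy group attacks the ester carbonyl through a four-membered ring whose collapse moves the acyl group onto carbon and releases the phenoxide of ynone 20. The phenoxide then adds to the β-carbon of the ynone in a 6-endo-dig oxa-Michael closure, and protonation gives the pyranone ring of flavone 21 with the new bonds C4–C4a, O1–C8a and O1–C2. The closest known reaction type is the fluoride-triggered insertion of arynes into the C–O bond of carboxylic acids to give ortho-hydroxyaryl ketones, which with arylpropiolic acids runs on to flavones in the same flask. No stereocentre is formed. The step needs regioselective addition to the unsymmetrical aryne, secured by the inductive effect and angle distortion of the benzyloxy group beside the silyl-bearing carbon, and 6-endo rather than 5-exo closure, secured by polarisation of the conjugated ynone toward its β-carbon.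

Step 11
Reactants: 21 5,7-bis(benzyloxy)-2-{4-[2,6-bis(benzyloxy)-4-(methoxymethoxy)phenoxy]phenyl}-4H-chromen-4-one
Product: 22 5,7-bis(benzyloxy)-2-{4-[2,6-bis(benzyloxy)-4-hydroxyphenoxy]phenyl}-4H-chromen-4-one
Conditions: conc. HCl (cat.), MeOH/THF, 45 °C
Reagents that add atoms: none
Why: Acid-catalysed acetal exchange with methanol removes the methoxymethyl group and frees the phenol that becomes O1 of the flavanone, while benzyl ethers and the flavone are stable to dilute acid.

**Chiral three-carbon fragment**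

Step 12
Reactants: 23 4-hydroxybenzaldehyde
Product: 24 benzyl 4-formylphenyl carbonate
Conditions: CbzCl, Et3N, CH2Cl2, 0 °C
Reagents that add atoms: benzyl chloroformate, O=C(Cl)OCc1ccccc1
Why: Acylation of the phenol with the chloroformate gives a benzyl carbonate that makes the para oxygen a weak donor, which suppresses benzylic ionisation later, and that is removed by hydrogenolysis.

Step 13
Reactants: 24 benzyl 4-formylphenyl carbonate; 25 allyl bromoacetate
Product: 26 racemic allyl 3-{4-[(benzyloxycarbonyl)oxy]phenyl}-3-hydroxypropanoate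
Conditions: Zn (activated), THF, 0 °C to rt; aq. NH4Cl
Reagents that add atoms: none
Why: In this Reformatsky reaction the zinc enolate adds to the aldehyde but is too mild to attack the aryl carbonate.

Step 14
Reactants: 26 racemic allyl 3-{4-[(benzyloxycarbonyl)oxy]phenyl}-3-hydroxypropanoate
Product: 27 allyl 3-{4-[(benzyloxycarbonyl)oxy]phenyl}-3-oxopropanoate
Conditions: Dess–Martin periodinane, CH2Cl2, rt
Reagents that add atoms: none
Why: Dess–Martin oxidation of the secondary benzylic alcohol gives the β-keto ester under neutral conditions that leave the carbonate and the allyl ester intact.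

Step 15
Reactants: 27 allyl 3-{4-[(benzyloxycarbonyl)oxy]phenyl}-3-oxopropanoate
Product: 28 allyl (3R)-3-{4-[(benzyloxycarbonyl)oxy]phenyl}-3-hydroxypropanoate
Conditions: RuCl(p-cymene)[(R,R)-TsDPEN] (cat.), HCO2H/Et3N (5:2), CH2Cl2, rt
Reagents that add atoms: none
Why: Noyori asymmetric transfer hydrogenation of the aryl ketone with the (R,R)-ligand should deliver hydride to the face that gives the (R)-carbinol, in the same sense as acetophenone to (R)-1-phenylethanol (aryl group held by the CH/π contact with the cymene ligand), and this sets the stereocentre that becomes C2.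

**Flavanone assembly**

Step 16
Reactants: 22 5,7-bis(benzyloxy)-2-{4-[2,6-bis(benzyloxy)-4-hydroxyphenoxy]phenyl}-4H-chromen-4-one; 28 allyl (3R)-3-{4-[(benzyloxycarbonyl)oxy]phenyl}-3-hydroxypropanoate
Product: 29 allyl (3S)-3-{3,5-bis(benzyloxy)-4-[4-(5,7-bis(benzyloxy)-4-oxo-4H-chromen-2-yl)phenoxy]phenoxy}-3-{4-[(benzyloxycarbonyl)oxy]phenyl}propanoate
Conditions: PPh3, DIAD, toluene, 0 °C to rt
Reagents that add atoms: none
Why: In this Mitsunobu etherification the phenol displaces the oxyphosphonium-activated benzylic alcohol by SN2 with inversion, turning the (R)-alcohol into the (S)-aryl ether, and the weakly donating carbonate on the aryl ring disfavours an SN1 pathway.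

Step 17
Reactants: 29 allyl (3S)-3-{3,5-bis(benzyloxy)-4-[4-(5,7-bis(benzyloxy)-4-oxo-4H-chromen-2-yl)phenoxy]phenoxy}-3-{4-[(benzyloxycarbonyl)oxy]phenyl}propanoate
Product: 30 (3S)-3-{3,5-bis(benzyloxy)-4-[4-(5,7-bis(benzyloxy)-4-oxo-4H-chromen-2-yl)phenoxy]phenoxy}-3-{4-[(benzyloxycarbonyl)oxy]phenyl}propanoic acid
Conditions: Pd(PPh3)4 (cat.), N-methylaniline, THF, rt
Reagents that add atoms: none
Why: Tsuji–Trost deallylation ionises the allyl ester to a π-allyl palladium complex that is captured by the weakly basic amine, freeing the acid under neutral conditions that spare the aryl carbonate and avoid β-elimination of the aryloxy group.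

Step 18
Reactants: 30 (3S)-3-{3,5-bis(benzyloxy)-4-[4-(5,7-bis(benzyloxy)-4-oxo-4H-chromen-2-yl)phenoxy]phenoxy}-3-{4-[(benzyloxycarbonyl)oxy]phenyl}propanoic acid
Product: 32 (2S)-5,7-bis(benzyloxy)-6-[4-(5,7-bis(benzyloxy)-4-oxo-4H-chromen-2-yl)phenoxy]-2-{4-[(benzyloxycarbonyl)oxy]phenyl}chroman-4-one, via mixed trifluoroacetic anhydride 31 (not isolated)
Conditions: (CF3CO)2O, CH2Cl2, 0 °C to rt
Reagents that add atoms: none
Why: Intramolecular Friedel–Crafts acylation through the mixed anhydride closes the six-membered chromanone ring at the position ortho to the ether oxygen, which is activated by three oxygen substituents and is equivalent to its mirror position, without involving the C2 stereocentre.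

Step 19
Reactants: 32 (2S)-5,7-bis(benzyloxy)-6-[4-(5,7-bis(benzyloxy)-4-oxo-4H-chromen-2-yl)phenoxy]-2-{4-[(benzyloxycarbonyl)oxy]phenyl}chroman-4-one
Product: 33 (2S)-5,7-dihydroxy-6-[4-(5,7-dihydroxy-4-oxo-4H-chromen-2-yl)phenoxy]-2-(4-hydroxyphenyl)chroman-4-one
Conditions: H2 (1 atm), Pd/C (10 wt% Pd), THF/MeOH, rt
Reagents that add atoms: none
Why: Catalytic hydrogenolysis cleaves the four benzyl ethers and the benzyl carbonate (which then loses CO2) under neutral conditions, so the base-sensitive flavanone stereocentre should not epimerise.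

**Compound list**

1 | 3,5-bis(benzyloxy)phenol | Oc1cc(OCc2ccccc2)cc(OCc2ccccc2)c1 | starting material
2 | 3,5-bis(benzyloxy)phenyl N-isopropylcarbamate | CC(C)NC(=O)Oc1cc(OCc2ccccc2)cc(OCc2ccccc2)c1 | intermediate
3 | 3,5-bis(benzyloxy)phenyl N-(tert-butyldimethylsilyl)-N-isopropylcarbamate | CC(C)N([Si](C)(C)C(C)(C)C)C(=O)Oc1cc(OCc2ccccc2)cc(OCc2ccccc2)c1 | intermediate
4 | 2-lithio derivative of 3 | [Li]c1c(OC(=O)N(C(C)C)[Si](C)(C)C(C)(C)C)cc(OCc2ccccc2)cc1OCc1ccccc1 | intermediate
5 | 3,5-bis(benzyloxy)-2-(trimethylsilyl)phenyl N-(tert-butyldimethylsilyl)-N-isopropylcarbamate | CC(C)N([Si](C)(C)C(C)(C)C)C(=O)Oc1cc(OCc2ccccc2)cc(OCc2ccccc2)c1[Si](C)(C)C | intermediate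
6 | 3,5-bis(benzyloxy)-2-(trimethylsilyl)phenyl N-isopropylcarbamate | CC(C)NC(=O)Oc1cc(OCc2ccccc2)cc(OCc2ccccc2)c1[Si](C)(C)C | intermediate
7 | 3,5-bis(benzyloxy)-2-(trimethylsilyl)phenol | Oc1cc(OCc2ccccc2)cc(OCc2ccccc2)c1[Si](C)(C)C | intermediate
8 | 3,5-bis(benzyloxy)-2-(trimethylsilyl)phenyl trifluoromethanesulfonate | C[Si](C)(C)c1c(OCc2ccccc2)cc(OCc2ccccc2)cc1OS(=O)(=O)C(F)(F)F | intermediate
9 | [2,6-bis(benzyloxy)-4-hydroxybenzylidene]dimethyliminium chloride | C[N+](C)=Cc1c(OCc2ccccc2)cc(O)cc1OCc1ccccc1.[Cl-] | intermediate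
10 | 2,6-bis(benzyloxy)-4-hydroxybenzaldehyde | O=Cc1c(OCc2ccccc2)cc(O)cc1OCc1ccccc1 | intermediate
11 | 2,6-bis(benzyloxy)-4-(methoxymethoxy)benzaldehyde | O=Cc1c(OCc2ccccc2)cc(OCOC)cc1OCc1ccccc1 | intermediate
12 | 2,6-bis(benzyloxy)-4-(methoxymethoxy)phenyl formate | O=COc1c(OCc2ccccc2)cc(OCOC)cc1OCc1ccccc1 | intermediate
13 | 2,6-bis(benzyloxy)-4-(methoxymethoxy)phenol | Oc1c(OCc2ccccc2)cc(OCOC)cc1OCc1ccccc1 | intermediate
14 | 4-fluorobenzaldehyde | O=Cc1ccc(F)cc1 | starting material
15 | 4-[2,6-bis(benzyloxy)-4-(methoxymethoxy)phenoxy]benzaldehyde | O=Cc1ccc(Oc2c(OCc3ccccc3)cc(OCOC)cc2OCc2ccccc2)cc1 | intermediate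
16 | 1,3-bis(benzyloxy)-2-[4-(2,2-dibromoethenyl)phenoxy]-5-(methoxymethoxy)benzene | BrC(Br)=Cc1ccc(Oc2c(OCc3ccccc3)cc(OCOC)cc2OCc2ccccc2)cc1 | intermediate
17 | lithium {4-[2,6-bis(benzyloxy)-4-(methoxymethoxy)phenoxy]phenyl}acetylide | [Li]C#Cc1ccc(Oc2c(OCc3ccccc3)cc(OCOC)cc2OCc2ccccc2)cc1 | intermediate
18 | 3-{4-[2,6-bis(benzyloxy)-4-(methoxymethoxy)phenoxy]phenyl}prop-2-ynoic acid | OC(=O)C#Cc1ccc(Oc2c(OCc3ccccc3)cc(OCOC)cc2OCc2ccccc2)cc1 | intermediate
19 | 3,5-bis(benzyloxy)benzyne | C1(OCc2ccccc2)=CC(OCc2ccccc2)=CC#C1 | intermediate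
20 | 1-[2,4-bis(benzyloxy)-6-hydroxyphenyl]-3-{4-[2,6-bis(benzyloxy)-4-(methoxymethoxy)phenoxy]phenyl}prop-2-yn-1-one | O=C(C#Cc1ccc(Oc2c(OCc3ccccc3)cc(OCOC)cc2OCc2ccccc2)cc1)c1c(O)cc(OCc2ccccc2)cc1OCc1ccccc1 | intermediate
21 | 5,7-bis(benzyloxy)-2-{4-[2,6-bis(benzyloxy)-4-(methoxymethoxy)phenoxy]phenyl}-4H-chromen-4-one | COCOc1cc(OCc2ccccc2)c(Oc2ccc(-c3cc(=O)c4c(OCc5ccccc5)cc(OCc5ccccc5)cc4o3)cc2)c(OCc2ccccc2)c1 | intermediate
22 | 5,7-bis(benzyloxy)-2-{4-[2,6-bis(benzyloxy)-4-hydroxyphenoxy]phenyl}-4H-chromen-4-one | Oc1cc(OCc2ccccc2)c(Oc2ccc(-c3cc(=O)c4c(OCc5ccccc5)cc(OCc5ccccc5)cc4o3)cc2)c(OCc2ccccc2)c1 | intermediate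
23 | 4-hydroxybenzaldehyde | O=Cc1ccc(O)cc1 | starting material
24 | benzyl 4-formylphenyl carbonate | O=Cc1ccc(OC(=O)OCc2ccccc2)cc1 | intermediate
25 | allyl bromoacetate | C=CCOC(=O)CBr | starting material
26 | racemic allyl 3-{4-[(benzyloxycarbonyl)oxy]phenyl}-3-hydroxypropanoate | C=CCOC(=O)CC(O)c1ccc(OC(=O)OCc2ccccc2)cc1 | intermediate
27 | allyl 3-{4-[(benzyloxycarbonyl)oxy]phenyl}-3-oxopropanoate | C=CCOC(=O)CC(=O)c1ccc(OC(=O)OCc2ccccc2)cc1 | intermediate
28 | allyl (3R)-3-{4-[(benzyloxycarbonyl)oxy]phenyl}-3-hydroxypropanoate | C=CCOC(=O)C[C@@H](O)c1ccc(OC(=O)OCc2ccccc2)cc1 | intermediate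
29 | allyl (3S)-3-{3,5-bis(benzyloxy)-4-[4-(5,7-bis(benzyloxy)-4-oxo-4H-chromen-2-yl)phenoxy]phenoxy}-3-{4-[(benzyloxycarbonyl)oxy]phenyl}propanoate | C=CCOC(=O)C[C@H](Oc1cc(OCc2ccccc2)c(Oc2ccc(-c3cc(=O)c4c(OCc5ccccc5)cc(OCc5ccccc5)cc4o3)cc2)c(OCc2ccccc2)c1)c1ccc(OC(=O)OCc2ccccc2)cc1 | intermediate
30 | (3S)-3-{3,5-bis(benzyloxy)-4-[4-(5,7-bis(benzyloxy)-4-oxo-4H-chromen-2-yl)phenoxy]phenoxy}-3-{4-[(benzyloxycarbonyl)oxy]phenyl}propanoic acid | OC(=O)C[C@H](Oc1cc(OCc2ccccc2)c(Oc2ccc(-c3cc(=O)c4c(OCc5ccccc5)cc(OCc5ccccc5)cc4o3)cc2)c(OCc2ccccc2)c1)c1ccc(OC(=O)OCc2ccccc2)cc1 | intermediate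
31 | mixed anhydride of acid 30 with trifluoroacetic acid | O=C(C[C@H](Oc1cc(OCc2ccccc2)c(Oc2ccc(-c3cc(=O)c4c(OCc5ccccc5)cc(OCc5ccccc5)cc4o3)cc2)c(OCc2ccccc2)c1)c1ccc(OC(=O)OCc2ccccc2)cc1)OC(=O)C(F)(F)F | intermediate
32 | (2S)-5,7-bis(benzyloxy)-6-[4-(5,7-bis(benzyloxy)-4-oxo-4H-chromen-2-yl)phenoxy]-2-{4-[(benzyloxycarbonyl)oxy]phenyl}chroman-4-one | O=C1C[C@@H](c2ccc(OC(=O)OCc3ccccc3)cc2)Oc2cc(OCc3ccccc3)c(Oc3ccc(-c4cc(=O)c5c(OCc6ccccc6)cc(OCc6ccccc6)cc5o4)cc3)c(OCc3ccccc3)c21 | intermediate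
33 | (2S)-5,7-dihydroxy-6-[4-(5,7-dihydroxy-4-oxo-4H-chromen-2-yl)phenoxy]-2-(4-hydroxyphenyl)chroman-4-one | O=C1C[C@@H](c2ccc(O)cc2)Oc2cc(O)c(Oc3ccc(-c4cc(=O)c5c(O)cc(O)cc5o4)cc3)c(O)c21 | target

**Step count and risks**

Total steps: 19. Longest linear sequence: 12 steps (steps 4–11 and 16–19, from compound 1).

Steps most likely to fail:

1. Step 10 (aryne insertion and oxa-Michael closure). The propiolate may lose CO2 at 125 °C before it meets the aryne, or the aryl anion may be protonated before acyl transfer, so that only the aryl ester forms. Fallback by the chalcone route, setting out from aldehyde 15 and coming back at flavone 21: commercial 2',4',6'-trihydroxyacetophenone is benzylated at its two non-chelated hydroxyls (BnBr, K2CO3, DMF) to 1-[2,4-bis(benzyloxy)-6-hydroxyphenyl]ethanone F1; Claisen–Schmidt condensation of this ketone with 15 (KOH, EtOH/THF) should give the 2'-hydroxychalcone F2; oxidative cyclisation (I2 cat., DMSO, 120 °C) should then give 21.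

2. Step 16 (Mitsunobu etherification). The activated β-hydroxy ester may undergo β-elimination to the cinnamate, or partial ionisation at the benzylic carbon may erode the inversion. Fallback that carries the carboxyl carbon as a vinyl group, setting out from aldehyde 24 and phenol 22 and coming back at acid 30: Keck allylation of 24 (allyltributylstannane, Ti(OiPr)4 with the BINOL enantiomer that delivers the (R)-alcohol, expected to be (R)-BINOL) gives benzyl 4-[(1R)-1-hydroxybut-3-en-1-yl]phenyl carbonate F3, which has no acidic α-hydrogen; Mitsunobu coupling with 22 (PPh3, DIAD) should give the (S)-homoallyl aryl ether F4; dihydroxylation and periodate cleavage (OsO4 cat., NMO; NaIO4) give the (S)-aldehyde F5; Pinnick oxidation (NaClO2, NaH2PO4, 2-methyl-2-butene) gives 30.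

3. Step 18 (Friedel–Crafts closure). Acid may ionise the benzylic C2–O bond, causing loss of configuration or retro-Michael cleavage, or benzyl groups may migrate on the very electron-rich ring. Fallback that closes the pyranone before the stereocentre exists, setting out from phenol 22 and coming back at target 33: oxa-Michael addition of 22 to ethyl propiolate (DABCO, CH2Cl2) gives the ethyl (E)-3-aryloxyacrylate F6; saponification (LiOH, THF/H2O) gives the acrylic acid F7; cyclodehydration (P2O5 in MeSO3H) gives the 5,7-bis(benzyloxy)-6-aryloxychromone F8; enantioselective conjugate addition of 4-(benzyloxy)phenylboronic acid (Pd(OCOCF3)2, the tert-butyl pyridinyl-oxazoline ligand enantiomer that gives the (2S) product, NH4PF6, H2O, ClCH2CH2Cl, 60 °C) gives the (2S)-flavanone pentabenzyl ether F9; hydrogenolysis (H2, Pd/C) gives 33.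

**Further compounds**

F1 | step 10 | 1-[2,4-bis(benzyloxy)-6-hydroxyphenyl]ethanone | CC(=O)c1c(O)cc(OCc2ccccc2)cc1OCc1ccccc1
F2 | step 10 | (E)-1-[2,4-bis(benzyloxy)-6-hydroxyphenyl]-3-{4-[2,6-bis(benzyloxy)-4-(methoxymethoxy)phenoxy]phenyl}prop-2-en-1-one | O=C(/C=C/c1ccc(Oc2c(OCc3ccccc3)cc(OCOC)cc2OCc2ccccc2)cc1)c1c(O)cc(OCc2ccccc2)cc1OCc1ccccc1
F3 | step 16 | benzyl 4-[(1R)-1-hydroxybut-3-en-1-yl]phenyl carbonate | C=CC[C@@H](O)c1ccc(OC(=O)OCc2ccccc2)cc1
F4 | step 16 | benzyl 4-[(1S)-1-{3,5-bis(benzyloxy)-4-[4-(5,7-bis(benzyloxy)-4-oxo-4H-chromen-2-yl)phenoxy]phenoxy}but-3-en-1-yl]phenyl carbonate | C=CC[C@H](Oc1cc(OCc2ccccc2)c(Oc2ccc(-c3cc(=O)c4c(OCc5ccccc5)cc(OCc5ccccc5)cc4o3)cc2)c(OCc2ccccc2)c1)c1ccc(OC(=O)OCc2ccccc2)cc1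
F5 | step 16 | benzyl 4-[(1S)-1-{3,5-bis(benzyloxy)-4-[4-(5,7-bis(benzyloxy)-4-oxo-4H-chromen-2-yl)phenoxy]phenoxy}-3-oxopropyl]phenyl carbonate | O=CC[C@H](Oc1cc(OCc2ccccc2)c(Oc2ccc(-c3cc(=O)c4c(OCc5ccccc5)cc(OCc5ccccc5)cc4o3)cc2)c(OCc2ccccc2)c1)c1ccc(OC(=O)OCc2ccccc2)cc1
F6 | step 18 | ethyl (E)-3-{3,5-bis(benzyloxy)-4-[4-(5,7-bis(benzyloxy)-4-oxo-4H-chromen-2-yl)phenoxy]phenoxy}acrylate | CCOC(=O)/C=C/Oc1cc(OCc2ccccc2)c(Oc2ccc(-c3cc(=O)c4c(OCc5ccccc5)cc(OCc5ccccc5)cc4o3)cc2)c(OCc2ccccc2)c1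
F7 | step 18 | (E)-3-{3,5-bis(benzyloxy)-4-[4-(5,7-bis(benzyloxy)-4-oxo-4H-chromen-2-yl)phenoxy]phenoxy}acrylic acid | OC(=O)/C=C/Oc1cc(OCc2ccccc2)c(Oc2ccc(-c3cc(=O)c4c(OCc5ccccc5)cc(OCc5ccccc5)cc4o3)cc2)c(OCc2ccccc2)c1
F8 | step 18 | 5,7-bis(benzyloxy)-6-[4-(5,7-bis(benzyloxy)-4-oxo-4H-chromen-2-yl)phenoxy]-4H-chromen-4-one | O=c1ccoc2cc(OCc3ccccc3)c(Oc3ccc(-c4cc(=O)c5c(OCc6ccccc6)cc(OCc6ccccc6)cc5o4)cc3)c(OCc3ccccc3)c12
F9 | step 18 | (2S)-5,7-bis(benzyloxy)-2-[4-(benzyloxy)phenyl]-6-[4-(5,7-bis(benzyloxy)-4-oxo-4H-chromen-2-yl)phenoxy]chroman-4-one | O=C1C[C@@H](c2ccc(OCc3ccccc3)cc2)Oc2cc(OCc3ccccc3)c(Oc3ccc(-c4cc(=O)c5c(OCc6ccccc6)cc(OCc6ccccc6)cc5o4)cc3)c(OCc3ccccc3)c21
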